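**Plan**

1. Numbering (prostanoid): C1 is the ester carbon, and C5=C6 and C7=C8 form the dienone side chain. The ring is C8–C12, with C9 the ketone, C10 the C–Cl carbon, C11 the =CH and C12 the carbinol carbon. C13–C20 is the octenyl chain.
2. Retrosynthetic cuts, in order: the acetyl C–O bond; C7=C8 (aldol condensation with a C1–C7 enal); both ring bonds of C10 (C9–C10 and C10=C11), which removes C10 and its chlorine from the ring; last C12–C13.
3. Enabling feature: the triad C9(=O)–C10(Cl)=C11H is what :CCl2 leaves when it inserts into the C9=C11 bond of a silyl enol ether. The five-membered ring C8–C9–C10–C11–C12 can therefore grow from the four-membered ring C8–C9–C11–C12.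
4. Stereochemistry: without C10 and C7 that cyclobutanone has a mirror plane through C9 and C12. C12 is set by an enantioselective deprotonation (chiral lithium amide) that tells C11H2 from C8H2, and it is not touched afterwards.
5. Forward order: octenyl addition to 3-(benzyloxy)cyclobutanone (C12–C13), unmasking of the prochiral ketone, desymmetrisation, ring expansion from four to five, aldol/dehydration (C7=C8), desilylation, acetylation.
6. Alkene geometry: 14Z comes from (Z)-oct-2-en-1-ol through a configurationally stable allylbarium, 5E from cross metathesis, 7E from an E1cB elimination.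

Key step: step 7

Assumption: the (R,R)-amide of step 6 is taken to remove a proton from the CH2 group that becomes C11. The sense of induction has to be confirmed on this substrate, and the equally available (S,S)-amine is used if it proves opposite.

**Route**

Step 1
Reactants: 1 (Z)-oct-2-en-1-ol
Product: 2 (Z)-1-chlorooct-2-ene
Conditions: NCS, Me2S, CH2Cl2, −20 → 0 °C
Reagents that add atoms: N-chlorosuccinimide, O=C1CCC(=O)N1Cl
Why: Corey–Kim-type chlorination, in which chloride displaces the alkoxysulfonium group by direct SN2 attack at the primary carbon, a process known to convert allylic alcohols without allylic transposition or loss of Z geometry; no stereocentre is formed.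

Step 2
Reactants: 2 (Z)-1-chlorooct-2-ene; 3 3-(benzyloxy)cyclobutan-1-one
Product: 5 3-(benzyloxy)-1-[(Z)-oct-2-en-1-yl]cyclobutan-1-ol (cis/trans mixture), via octenylbarium chloride 4 (not isolated)
Conditions: BaI2, lithium biphenylide (2 equiv), THF, rt; 2, −78 °C; 3, −78 °C; 1 M HCl
Reagents that add atoms: none
Why: Allylbarium addition to a ketone: allylbarium chlorides made from reactive barium at −78 °C keep their Z geometry and, unlike allylmagnesium or allylzinc reagents, attack carbonyl groups through the α-carbon, so the linear (Z)-octenyl carbinol should form; the cis/trans relation of the ring substituents does not matter because the benzyloxy carbon becomes the ketone C9 in step 5.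

Step 3
Reactants: 5 3-(benzyloxy)-1-[(Z)-oct-2-en-1-yl]cyclobutan-1-ol
Product: 6 [3-(benzyloxy)-1-[(Z)-oct-2-en-1-yl]cyclobutoxy](tert-butyl)dimethylsilane
Conditions: TBSOTf, 2,6-lutidine, CH2Cl2, 0 °C → rt
Reagents that add atoms: tert-butyldimethylsilyl trifluoromethanesulfonate, CC(C)(C)[Si](C)(C)OS(=O)(=O)C(F)(F)F
Why: Standard silylation of a hindered tertiary alcohol with a silyl triflate and a non-nucleophilic base; the bulky, poorly leaving silyloxy group is needed for the two later enolisations and for the facial bias in step 6.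

Step 4
Reactants: 6 [3-(benzyloxy)-1-[(Z)-oct-2-en-1-yl]cyclobutoxy](tert-butyl)dimethylsilane
Product: 7 3-(tert-butyldimethylsilyloxy)-3-[(Z)-oct-2-en-1-yl]cyclobutan-1-ol
Conditions: lithium 4,4'-di-tert-butylbiphenylide, THF, −78 °C; H2O at −78 °C
Reagents that add atoms: none
Why: Reductive cleavage of the benzylic C–O bond by an arene radical anion, which leaves the isolated Z alkene (this rules out hydrogenolysis) and the silyl ether untouched, and the quench at −78 °C forestalls transannular silyl migration to the new alkoxide.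

Step 5
Reactants: 7 3-(tert-butyldimethylsilyloxy)-3-[(Z)-oct-2-en-1-yl]cyclobutan-1-ol
Product: 8 3-(tert-butyldimethylsilyloxy)-3-[(Z)-oct-2-en-1-yl]cyclobutan-1-one (achiral, mirror plane through C9 and C12)
Conditions: Dess–Martin periodinane, CH2Cl2, rt
Reagents that add atoms: none
Why: Dess–Martin oxidation under essentially neutral conditions, which merges both diastereomers of 7 into one prochiral ketone and avoids base-induced β-elimination of the silyloxy group.

Step 6
Reactants: 8 3-(tert-butyldimethylsilyloxy)-3-[(Z)-oct-2-en-1-yl]cyclobutan-1-one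
Product: 10 (3S)-3-(tert-butyldimethylsilyloxy)-3-[(Z)-oct-2-en-1-yl]-1-(triethylsilyloxy)cyclobut-1-ene, via lithium enolate 9 (not isolated)
Conditions: (R,R)-bis(1-phenylethyl)amine, n-BuLi, LiCl, THF; Et3SiCl present (internal quench), −100 °C; cold work-up, amine removed, kept below 0 °C
Reagents that add atoms: chlorotriethylsilane, CC[Si](Cl)(CC)CC
Why: Enantioselective deprotonation of a prochiral ketone with a C2-symmetric chiral lithium amide under internal silyl quench, a reaction type established for 3-substituted and 3,3-disubstituted cyclobutanones: the amide takes a proton from only one of the two enantiotopic CH2 groups (the one that becomes C11), on the face away from the bulky OTBS group, which makes C12 a stereocentre (S in 10), while −100 °C and the poor silyloxide leaving group suppress β-elimination from 9.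

Step 7
Reactants: 10 (3S)-3-(tert-butyldimethylsilyloxy)-3-[(Z)-oct-2-en-1-yl]-1-(triethylsilyloxy)cyclobut-1-ene
Product: 12 (4S)-4-(tert-butyldimethylsilyloxy)-2-chloro-4-[(Z)-oct-2-en-1-yl]cyclopent-2-en-1-one, via dichlorobicyclopentane 11 (not isolated)
Conditions: CHCl3 (excess), KOtBu (about 1.5 equiv, added in portions), pentane, −30 → 0 °C
Reagents that add atoms: chloroform, ClC(Cl)Cl
Why: KOtBu and CHCl3 give singlet :CCl2, which adds in a concerted [2+1] cheletropic step to the electron-rich, strained C9=C11 enol-ether bond of 10 to give the 5,5-dichloro-1-siloxybicyclo[2.1.0]pentane 11; ring strain and the push of the siloxy group then drive the disrotatory two-electron cyclopropyl-to-allyl opening of the central C9–C11 bond with loss of the endo chloride, and chloride strips Et3Si from the 2-chloro-1-siloxyallyl cation to leave the C9(=O)–C10(Cl)=C11H unit of 12. The closest known reaction type is the dihalocarbene one-carbon ring expansion of cyclic silyl enol ethers to 2-halocycloalk-2-enones. The only ring closed is the transient cyclopropane ([2+1] cycloaddition); the five-membered ring is not closed by a cyclisation but is the periphery of 11 that remains once the zero-atom bridge breaks, so the four-membered ring C8–C9–C11–C12 grows by the single atom C10. The two bridgehead stereocentres of 11 (C9 and C11) are transient and both facial adducts converge on 12, while C12 is not touched and keeps the configuration fixed in step 6. Regiochemistry is built in, because the carbene carbon can only end between C9 and C11 and keeps one chlorine; the selectivity needed is chemoselectivity over the C14=C15 alkene, secured by the much higher nucleophilicity of the siloxy-substituted cyclobutene towards the electrophilic carbene and by limiting the base. Working at or below 0 °C keeps 10, a 3-siloxycyclobutene, from conrotatory opening to a 1,3-bis(siloxy)diene, and the excess of CHCl3 keeps the base-sensitive 12 from prolonged contact with alkoxide.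

Step 8
Reactants: 13 methyl hex-5-enoate; 14 (E)-crotonaldehyde
Product: 15 methyl (E)-7-oxohept-5-enoate
Conditions: second-generation Hoveyda–Grubbs catalyst RuCl2(H2IMes)(=CH-C6H4-2-OiPr) (2 mol %), CH2Cl2, 40 °C
Reagents that add atoms: none
Why: Cross metathesis of a terminal alkene with an enal partner, a well-precedented and strongly E-selective route to γ-alkyl enals that is driven by loss of propene and sets the 5E alkene.

Step 9
Reactants: 12 (4S)-4-(tert-butyldimethylsilyloxy)-2-chloro-4-[(Z)-oct-2-en-1-yl]cyclopent-2-en-1-one; 15 methyl (E)-7-oxohept-5-enoate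
Product: 17 methyl (5E)-7-[(2S)-2-(tert-butyldimethylsilyloxy)-4-chloro-2-[(Z)-oct-2-en-1-yl]-5-oxocyclopent-3-en-1-yl]-7-hydroxyhept-5-enoate (mixture at C7 and C8), via lithium dienolate 16 (not isolated)
Conditions: LiN(iPr)2, THF, −78 °C; 15, −78 °C; AcOH, −78 °C
Reagents that add atoms: none
Why: Directed aldol addition: C8H2 is the only enolisable position of 12, the lithium cross-conjugated dienolate adds 1,2 to the enal at −78 °C as known for 4-silyloxycyclopent-2-enones, loss of silyloxide would give an antiaromatic cyclopentadienone and is therefore slow, and the uncontrolled new centres C7 and C8 are erased in step 10.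

Step 10
Reactants: 17 methyl (5E)-7-[(2S)-2-(tert-butyldimethylsilyloxy)-4-chloro-2-[(Z)-oct-2-en-1-yl]-5-oxocyclopent-3-en-1-yl]-7-hydroxyhept-5-enoate
Product: 19 methyl (5E,7E)-7-[(2R)-2-(tert-butyldimethylsilyloxy)-4-chloro-2-[(Z)-oct-2-en-1-yl]-5-oxocyclopent-3-en-1-ylidene]hept-5-enoate, via allylic mesylate 18 (not isolated)
Conditions: MsCl, Et3N, DMAP (cat.), CH2Cl2, −20 °C → rt
Reagents that add atoms: none
Why: Mesylation followed by E1cB elimination, the usual dehydration of such aldols: passage through the enolate should let the more stable 7E geometry prevail (C6 anti to the C9 carbonyl, so the vinyl group is not pressed against the carbonyl oxygen), any 7Z isomer is removed by chromatography, and the C12 descriptor changes from S to R only because C8 gains CIP rank.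

Step 11
Reactants: 19 methyl (5E,7E)-7-[(2R)-2-(tert-butyldimethylsilyloxy)-4-chloro-2-[(Z)-oct-2-en-1-yl]-5-oxocyclopent-3-en-1-ylidene]hept-5-enoate
Product: 20 methyl (5E,7E)-7-[(2R)-4-chloro-2-hydroxy-2-[(Z)-oct-2-en-1-yl]-5-oxocyclopent-3-en-1-ylidene]hept-5-enoate
Conditions: HF·pyridine, MeCN, 0 °C → rt
Reagents that add atoms: none
Why: Fluoride-mediated cleavage of the tertiary silyl ether in a mildly acidic medium, which spares the base-sensitive cross-conjugated dienone, the methyl ester and the C12–O bond.

Step 12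
Reactants: 20 methyl (5E,7E)-7-[(2R)-4-chloro-2-hydroxy-2-[(Z)-oct-2-en-1-yl]-5-oxocyclopent-3-en-1-ylidene]hept-5-enoate
Product: 21 methyl (5E,7E)-7-[(2R)-2-acetoxy-4-chloro-2-[(Z)-oct-2-en-1-yl]-5-oxocyclopent-3-en-1-ylidene]hept-5-enoate (target)
Conditions: Ac2O, DMAP, Et3N, CH2Cl2, rt
Reagents that add atoms: acetic anhydride, CC(=O)OC(C)=O
Why: DMAP-catalysed acyl transfer to the tertiary alcohol, the usual last step for 12-acetoxy marine prostanoids; only the O–H bond reacts, so C12 keeps its R configuration.

**Compound list**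

| No. | Name | SMILES | Role |
|---|---|---|---|
| 1 | (Z)-oct-2-en-1-ol | CCCCC/C=C\CO | starting material |
| 2 | (Z)-1-chlorooct-2-ene | CCCCC/C=C\CCl | intermediate |
| 3 | 3-(benzyloxy)cyclobutan-1-one | O=C1CC(OCc2ccccc2)C1 | starting material |
| 4 | (Z)-oct-2-en-1-ylbarium chloride (not isolated) | CCCCC/C=C\C[Ba]Cl | intermediate |
| 5 | 3-(benzyloxy)-1-[(Z)-oct-2-en-1-yl]cyclobutan-1-ol (cis/trans mixture) | CCCCC/C=C\CC1(O)CC(OCc2ccccc2)C1 | intermediate |
| 6 | [3-(benzyloxy)-1-[(Z)-oct-2-en-1-yl]cyclobutoxy](tert-butyl)dimethylsilane (cis/trans mixture) | CCCCC/C=C\CC1(O[Si](C)(C)C(C)(C)C)CC(OCc2ccccc2)C1 | intermediate |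
| 7 | 3-(tert-butyldimethylsilyloxy)-3-[(Z)-oct-2-en-1-yl]cyclobutan-1-ol (cis/trans mixture) | CCCCC/C=C\CC1(O[Si](C)(C)C(C)(C)C)CC(O)C1 | intermediate |
| 8 | 3-(tert-butyldimethylsilyloxy)-3-[(Z)-oct-2-en-1-yl]cyclobutan-1-one | CCCCC/C=C\CC1(O[Si](C)(C)C(C)(C)C)CC(=O)C1 | intermediate |
| 9 | lithium (S)-enolate of 8 (not isolated) | CCCCC/C=C\C[C@@]1(O[Si](C)(C)C(C)(C)C)C=C(O[Li])C1 | intermediate |
| 10 | (3S)-3-(tert-butyldimethylsilyloxy)-3-[(Z)-oct-2-en-1-yl]-1-(triethylsilyloxy)cyclobut-1-ene | CCCCC/C=C\C[C@@]1(O[Si](C)(C)C(C)(C)C)C=C(O[Si](CC)(CC)CC)C1 | intermediate |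
| 11 | (3S)-3-(tert-butyldimethylsilyloxy)-5,5-dichloro-3-[(Z)-oct-2-en-1-yl]-1-(triethylsilyloxy)bicyclo[2.1.0]pentane (both facial adducts, not isolated) | CCCCC/C=C\C[C@@]1(O[Si](C)(C)C(C)(C)C)C2C(Cl)(Cl)C2(O[Si](CC)(CC)CC)C1 | intermediate |
| 12 | (4S)-4-(tert-butyldimethylsilyloxy)-2-chloro-4-[(Z)-oct-2-en-1-yl]cyclopent-2-en-1-one | CCCCC/C=C\C[C@@]1(O[Si](C)(C)C(C)(C)C)C=C(Cl)C(=O)C1 | intermediate |
| 13 | methyl hex-5-enoate | C=CCCCC(=O)OC | starting material |
| 14 | (E)-crotonaldehyde | C/C=C/C=O | starting material |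
| 15 | methyl (E)-7-oxohept-5-enoate | COC(=O)CCC/C=C/C=O | intermediate |
| 16 | lithium cross-conjugated dienolate of 12 (not isolated) | CCCCC/C=C\C[C@@]1(O[Si](C)(C)C(C)(C)C)C=C(Cl)C(O[Li])=C1 | intermediate |
| 17 | methyl (5E)-7-[(2S)-2-(tert-butyldimethylsilyloxy)-4-chloro-2-[(Z)-oct-2-en-1-yl]-5-oxocyclopent-3-en-1-yl]-7-hydroxyhept-5-enoate (mixture at C7 and C8) | CCCCC/C=C\C[C@@]1(O[Si](C)(C)C(C)(C)C)C=C(Cl)C(=O)C1C(O)/C=C/CCCC(=O)OC | intermediate |
| 18 | C7 methanesulfonate of 17 (not isolated) | CCCCC/C=C\C[C@@]1(O[Si](C)(C)C(C)(C)C)C=C(Cl)C(=O)C1C(OS(C)(=O)=O)/C=C/CCCC(=O)OC | intermediate |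
| 19 | methyl (5E,7E)-7-[(2R)-2-(tert-butyldimethylsilyloxy)-4-chloro-2-[(Z)-oct-2-en-1-yl]-5-oxocyclopent-3-en-1-ylidene]hept-5-enoate | CCCCC/C=C\C[C@@]1(O[Si](C)(C)C(C)(C)C)C=C(Cl)C(=O)/C1=C/C=C/CCCC(=O)OC | intermediate |
| 20 | methyl (5E,7E)-7-[(2R)-4-chloro-2-hydroxy-2-[(Z)-oct-2-en-1-yl]-5-oxocyclopent-3-en-1-ylidene]hept-5-enoate | CCCCC/C=C\C[C@@]1(O)C=C(Cl)C(=O)/C1=C/C=C/CCCC(=O)OC | intermediate |
| 21 | methyl (5E,7E)-7-[(2R)-2-acetoxy-4-chloro-2-[(Z)-oct-2-en-1-yl]-5-oxocyclopent-3-en-1-ylidene]hept-5-enoate | CCCCC/C=C\C[C@@]1(OC(C)=O)C=C(Cl)C(=O)/C1=C/C=C/CCCC(=O)OC | target |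

Total step count: 12. Longest linear sequence: 11 (steps 1–7 and 9–12).

**Steps most likely to fail**

**Step 6: weak discrimination between the enantiotopic CH2 groups.** The OTBS group and the CH2 chain at C12 may not differ enough to fix the face from which the proton is taken, which would erode the enantiomeric purity.
- The fallback sets out from 8 and comes back at 12.
- 8 is enolised with LiN(iPr)2/Et3SiCl to the racemic enol silane F1.
- F1 is ring-expanded under the conditions of step 7 to the racemic chloroenone F2.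
- The racemate is divided by a catalyst-controlled Corey–Bakshi–Shibata reduction ((S)-2-methyl-CBS-oxazaborolidine, BH3·SMe2). 2-Halo enones are very good substrates for this reduction.
- Both enantiomers should receive hydride on the same carbonyl face. They then become diastereomers, the (1R,4S)-alcohol F3 and the (1R,4R)-alcohol F4, which can be separated on silica.
- Dess–Martin oxidation of F3 gives 12. At most half of the material is used.

**Step 7: competing reactions around the carbene step.** These are carbene addition to the C14=C15 alkene, attack of alkoxide or trichloromethyl anion on the freshly formed chloroenone, and thermal opening of the siloxycyclobutene.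
- The fallback sets out from 10 and comes back at 12. It brings C10 in as CH2 under non-basic conditions and adds the chlorine afterwards.
- Simmons–Smith cyclopropanation (Et2Zn, CH2I2) of the enol ether gives the siloxybicyclopentane F5.
- FeCl3 in DMF opens the central bond oxidatively to the β-chloro ketone F6.
- NaOAc in MeOH eliminates to the chlorine-free enone F7.
- Nucleophilic epoxidation (H2O2, NaOH, MeOH) touches only the enone and gives the epoxy ketone F8.
- HCl in Et2O opens F8 at the α-carbon to the chlorohydrin F9, which loses water to give 12.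

**Step 2: loss of α-regioselectivity or Z geometry.** Equilibration of the allyl metal would cause this, and the reagent could also enolise the cyclobutanone.
- The fallback sets out from 3 and comes back at 6. It builds the Z alkene by olefination instead of transferring it.
- CH2=CHCH2MgBr adds to 3 to give the allyl carbinol F10.
- TBSOTf/2,6-lutidine gives the silyl ether F11.
- Ozonolysis with PPh3 work-up gives the aldehyde F12.
- A salt-free Wittig reaction with hexyltriphenylphosphonium bromide and NaN(SiMe3)2 in THF at −78 °C gives 6 with the Z alkene.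

**Further compounds**

F1 | step 6 | racemic 3-(tert-butyldimethylsilyloxy)-3-[(Z)-oct-2-en-1-yl]-1-(triethylsilyloxy)cyclobut-1-ene | CCCCC/C=C\CC1(O[Si](C)(C)C(C)(C)C)C=C(O[Si](CC)(CC)CC)C1
F2 | step 6 | racemic 4-(tert-butyldimethylsilyloxy)-2-chloro-4-[(Z)-oct-2-en-1-yl]cyclopent-2-en-1-one | CCCCC/C=C\CC1(O[Si](C)(C)C(C)(C)C)C=C(Cl)C(=O)C1
F3 | step 6 | (1R,4S)-4-(tert-butyldimethylsilyloxy)-2-chloro-4-[(Z)-oct-2-en-1-yl]cyclopent-2-en-1-ol | CCCCC/C=C\C[C@@]1(O[Si](C)(C)C(C)(C)C)C=C(Cl)[C@H](O)C1
F4 | step 6 | (1R,4R)-4-(tert-butyldimethylsilyloxy)-2-chloro-4-[(Z)-oct-2-en-1-yl]cyclopent-2-en-1-ol | CCCCC/C=C\C[C@]1(O[Si](C)(C)C(C)(C)C)C=C(Cl)[C@H](O)C1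
F5 | step 7 | (3S)-3-(tert-butyldimethylsilyloxy)-3-[(Z)-oct-2-en-1-yl]-1-(triethylsilyloxy)bicyclo[2.1.0]pentane | CCCCC/C=C\C[C@@]1(O[Si](C)(C)C(C)(C)C)C2CC2(O[Si](CC)(CC)CC)C1
F6 | step 7 | (4S)-4-(tert-butyldimethylsilyloxy)-3-chloro-4-[(Z)-oct-2-en-1-yl]cyclopentan-1-one (C3 epimers) | CCCCC/C=C\C[C@@]1(O[Si](C)(C)C(C)(C)C)C(Cl)CC(=O)C1
F7 | step 7 | (4S)-4-(tert-butyldimethylsilyloxy)-4-[(Z)-oct-2-en-1-yl]cyclopent-2-en-1-one | CCCCC/C=C\C[C@@]1(O[Si](C)(C)C(C)(C)C)C=CC(=O)C1
F8 | step 7 | (4S)-4-(tert-butyldimethylsilyloxy)-4-[(Z)-oct-2-en-1-yl]-6-oxabicyclo[3.1.0]hexan-2-one | CCCCC/C=C\C[C@@]1(O[Si](C)(C)C(C)(C)C)C2OC2C(=O)C1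
F9 | step 7 | (4S)-4-(tert-butyldimethylsilyloxy)-2-chloro-3-hydroxy-4-[(Z)-oct-2-en-1-yl]cyclopentan-1-one | CCCCC/C=C\C[C@@]1(O[Si](C)(C)C(C)(C)C)C(O)C(Cl)C(=O)C1
F10 | step 2 | 1-allyl-3-(benzyloxy)cyclobutan-1-ol | C=CCC1(O)CC(OCc2ccccc2)C1
F11 | step 2 | [1-allyl-3-(benzyloxy)cyclobutoxy](tert-butyl)dimethylsilane | C=CCC1(O[Si](C)(C)C(C)(C)C)CC(OCc2ccccc2)C1
F12 | step 2 | 2-[3-(benzyloxy)-1-(tert-butyldimethylsilyloxy)cyclobutyl]acetaldehyde | O=CCC1(O[Si](C)(C)C(C)(C)C)CC(OCc2ccccc2)C1
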